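**Plan**

1. Retrosynthesis, last bonds first: the three benzyl and two silyl ethers are removed, then the ring A aryl–C(=O) bond is cut (Friedel–Crafts with the chiral acid chloride), then the two outer-ring aryl–acetyl bonds (ortho-formylation, methyl addition, oxidation).
2. In each outer ring two bonds are then cut, C(OH)–C(bridge) and C(OSi)–C(CH3). This leads back to a ring A bis(siloxyalkyne) and two molecules of 3-methoxy-2-methylcyclobutenone.
3. The feature that allows this: round each outer benzene ring the six carbons carry OH, the CH2 bridge, OH, CH3, OCH3 and acetyl. The bridge carbon and one neighbouring C–O are the two carbons of a siloxyalkyne; the other four (C–OH, C–H that later takes the acetyl, C–OCH3, C–CH3) are the vinylketene from the cyclobutenone.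
4. The bis(siloxyalkyne) comes from a ring A bis(arylacetate) by ester-to-ynolate homologation, the diester from dibromo-tris(benzyloxy)benzene by twofold Pd-catalysed coupling with two equivalents of a zinc ester enolate, and the cyclobutenone from 1-methoxypropyne and ketene.
5. Forward order: ring A is bought as phloroglucinol; both outer rings are formed together in one thermal operation; then come the two acetyl groups, the ring A acyl group and the deprotections.
6. The single stereocentre (R) is bought with (R)-2-methylbutanoic acid and enters late as the acid chloride; no later step is basic enough to enolise the ketone.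

Key step: step 7

Remark on the chemistry: ketene for step 6 is assumed to be supplied as a gas stream from the pyrolysis of acetone.

**Route**

Step 1
Reactants: 1 phloroglucinol
Product: 2 1,3,5-tris(benzyloxy)benzene
Conditions: BnBr (3.3 equiv), K2CO3, DMF, 60 °C
Reagents that add atoms: benzyl bromide, BrCc1ccccc1
Why: Williamson ether synthesis: in DMF the potassium phenoxides of 1 should be alkylated chiefly on oxygen, and benzyl is chosen because it tolerates the organolithium, zinc, thermal and Lewis acid steps ahead and leaves at the end under neutral hydrogenolysis.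

Step 2
Reactants: 2 1,3,5-tris(benzyloxy)benzene
Product: 3 1,3,5-tris(benzyloxy)-2,4-dibromobenzene
Conditions: NBS (2.0 equiv), CH2Cl2, −20 → 0 °C
Reagents that add atoms: N-bromosuccinimide, O=C1CCC(=O)N1Br
Why: Electrophilic aromatic bromination: the three free positions of 2 are equivalent and each bromine lowers the reactivity of the ring, so two equivalents of NBS at low temperature should stop at the 2,4-dibromide.

Step 3
Reactants: 3 1,3,5-tris(benzyloxy)-2,4-dibromobenzene; 4 ethyl bromoacetate (2.5 equiv)
Product: 6 diethyl 2,2'-[2,4,6-tris(benzyloxy)-1,3-phenylene]diacetate, via bromo(2-ethoxy-2-oxoethyl)zinc 5 (not isolated)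
Conditions: 4 (2.5 equiv), Zn dust (3 equiv, TMSCl-activated), THF, 40 °C; then 3 (1 equiv), Pd2(dba)3 (2.5 mol %), XPhos (10 mol %), THF, 65 °C
Reagents that add atoms: none
Why: Twofold Negishi-type cross-coupling of a Reformatsky reagent (Pd-catalysed α-arylation of a zinc ester enolate), in which one molecule of 5 made from 4 is consumed at each of the two C–Br bonds of 3: the bulky, electron-rich biarylphosphine should allow oxidative addition and reductive elimination at bromides flanked by two alkoxy groups, and the weakly basic zinc enolate leaves benzyl ethers and the product ester untouched.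

Step 4
Reactants: 6 diethyl 2,2'-[2,4,6-tris(benzyloxy)-1,3-phenylene]diacetate
Product: 8 1,3,5-tris(benzyloxy)-2,4-bis[3-(triisopropylsilyloxy)prop-2-yn-1-yl]benzene, via dilithium bis(ynolate) 7 (not isolated)
Conditions: CH2Br2, lithium 2,2,6,6-tetramethylpiperidide, THF, −78 °C; LiN(SiMe3)2; n-BuLi, −78 °C → rt; TIPSCl, −78 → 0 °C (each reagent in at least twofold amount, one portion per ester group)
Reagents that add atoms: dibromomethane, BrCBr; chlorotriisopropylsilane, CC(C)[Si](Cl)(C(C)C)C(C)C
Why: Kowalski ester homologation stopped at the ynolate: at −78 °C dibromomethyllithium should add to each ester carbonyl faster than it deprotonates the flanked benzylic CH2, bromine–lithium exchange then triggers the carbenoid 1,2-shift of the arylmethyl group that gives ynolate 7, and the bulky chlorosilane silylates 7 on oxygen rather than on carbon.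

Step 5
Reactants: 9 2-chloro-1,1-dimethoxyethane (chloroacetaldehyde dimethyl acetal)
Product: 11 1-methoxyprop-1-yne, via sodium methoxyethynide 10 (not isolated)
Conditions: NaNH2 (3 equiv), liquid NH3, −33 °C; then MeI; distillation
Reagents that add atoms: iodomethane, CI
Why: Base-induced double elimination (loss of methanol and HCl) from the chloroacetal gives the sodium alkoxyacetylide 10, and its C-methylation in the same flask is the standard preparation of 1-alkoxyalk-1-ynes.

Step 6
Reactants: 11 1-methoxyprop-1-yne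
Product: 12 3-methoxy-2-methylcyclobut-2-en-1-one
Conditions: ketene (gas), CH2Cl2, −20 °C → rt
Reagents that add atoms: ketene, C=C=O
Why: Thermal [2+2] cycloaddition of ketene to an ynol ether: the alkyne carbon remote from oxygen is the nucleophile and bonds to the ketene carbonyl carbon, which places methyl at C2 and methoxy at C3 of the cyclobutenone.

Step 7
Reactants: 8 1,3,5-tris(benzyloxy)-2,4-bis[3-(triisopropylsilyloxy)prop-2-yn-1-yl]benzene; 12 3-methoxy-2-methylcyclobut-2-en-1-one (2.5 equiv)
Product: 17 1,3,5-tris(benzyloxy)-2,4-bis[2-hydroxy-4-methoxy-5-methyl-6-(triisopropylsilyloxy)benzyl]benzene, via vinylketene 13 (not isolated), via twofold cyclobutenone adduct 14 (not isolated), via bis(dienylketene) 15 (not isolated), via bis(cyclohexadienone) 16 (not isolated)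
Conditions: 12 added in portions, toluene, 80 → 100 °C, argon
Reagents that add atoms: none
Why: Each molecule of 12 undergoes thermal 4π electrocyclic ring opening to vinylketene 13, which adds [2+2] across one siloxyalkyne arm of 8 to give the 4-vinylcyclobutenone 14; a second 4π opening leads to dienylketene 15, 6π electrocyclisation closes the six-membered ring as cyclohexadienone 16, and enolisation gives the phenol. The closest known reaction is the Danheiser benzannulation of cyclobutenones with trialkylsilyloxyalkynes, which gives resorcinol monosilyl ethers; here it is run on two arms of one substrate. Both outer rings close in the same mode, a thermal disrotatory 6π electrocyclisation of a dienylketene in which the ketene carbon bonds to the terminal CH2, followed by tautomerisation to the arene. No stereocentre is formed in 17, since the quaternary carbon of 14 is lost in the second ring opening. The selectivity required is the orientation of the [2+2] step, and the polarisation of the ynol ether secures it: the alkyne carbon β to the silyloxy oxygen is the nucleophilic one and attacks the central ketene carbon, so that in each new ring the free hydroxyl lies beside the bridge carbon and the silyloxy group beside the methyl-bearing carbon. The two arms are separated by ring A and two sp3 carbons and should react independently, and benzyl ethers, silyl ethers and the phenols formed are inert in hot toluene without acid or base.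

Step 8
Reactants: 17 1,3,5-tris(benzyloxy)-2,4-bis[2-hydroxy-4-methoxy-5-methyl-6-(triisopropylsilyloxy)benzyl]benzene
Product: 19 1,3,5-tris(benzyloxy)-2,4-bis[3-formyl-2-hydroxy-4-methoxy-5-methyl-6-(triisopropylsilyloxy)benzyl]benzene, via bis(hydroxymethyl) compound 18 (not isolated)
Conditions: MgCl2, Et3N, (CH2O)n, MeCN, reflux
Reagents that add atoms: formaldehyde (as paraformaldehyde), C=O
Why: Magnesium-mediated ortho-formylation of phenols (Casnati–Skattebøl reaction): the magnesium phenoxide of each outer ring delivers formaldehyde to its only free ortho carbon and a second formaldehyde oxidises the benzylic alkoxide of 18 by hydride transfer, whereas ring A has no free hydroxyl and meets no acid, so its free carbon is not attacked (an acyl shift from oxygen under Lewis acid could cross over to that carbon, and a photochemical one would endanger the benzyl ethers).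

Step 9
Reactants: 19 1,3,5-tris(benzyloxy)-2,4-bis[3-formyl-2-hydroxy-4-methoxy-5-methyl-6-(triisopropylsilyloxy)benzyl]benzene
Product: 20 1,3,5-tris(benzyloxy)-2,4-bis[2-hydroxy-3-(1-hydroxyethyl)-4-methoxy-5-methyl-6-(triisopropylsilyloxy)benzyl]benzene (mixture of diastereomers)
Conditions: MeMgBr (6 equiv), THF, −78 → 0 °C; pH 7 buffer
Reagents that add atoms: methylmagnesium bromide, C[Mg]Br
Why: Grignard addition to the two aldehydes after deprotonation of the phenols; the two new carbinol centres form without control and are removed in step 10, so 20 is carried on as a mixture.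

Step 10
Reactants: 20 1,3,5-tris(benzyloxy)-2,4-bis[2-hydroxy-3-(1-hydroxyethyl)-4-methoxy-5-methyl-6-(triisopropylsilyloxy)benzyl]benzene
Product: 21 1,3,5-tris(benzyloxy)-2,4-bis[3-acetyl-2-hydroxy-4-methoxy-5-methyl-6-(triisopropylsilyloxy)benzyl]benzene
Conditions: activated MnO2 (excess), CH2Cl2, rt
Reagents that add atoms: none
Why: MnO2 oxidation of benzylic alcohols: the heterogeneous oxidant should take the secondary benzylic carbinols to ketones that are stabilised by hydrogen bonding to the neighbouring phenol, without touching benzyl ethers, silyl ethers or the diarylmethane CH2 groups.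

Step 11
Reactants: 22 (R)-2-methylbutanoic acid
Product: 23 (R)-2-methylbutanoyl chloride
Conditions: (COCl)2, DMF (cat.), CH2Cl2, 0 °C → rt; volatiles removed
Reagents that add atoms: oxalyl chloride, O=C(Cl)C(=O)Cl
Why: Acid chloride formation with oxalyl chloride under catalytic Vilsmeier activation; no base is present, so no ketene can form and the α-stereocentre should keep its R configuration.

Step 12
Reactants: 21 1,3,5-tris(benzyloxy)-2,4-bis[3-acetyl-2-hydroxy-4-methoxy-5-methyl-6-(triisopropylsilyloxy)benzyl]benzene; 23 (R)-2-methylbutanoyl chloride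
Product: 24 (2R)-1-{2,4,6-tris(benzyloxy)-3,5-bis[3-acetyl-2-hydroxy-4-methoxy-5-methyl-6-(triisopropylsilyloxy)benzyl]phenyl}-2-methylbutan-1-one
Conditions: SnCl4, CH2Cl2, −78 → −20 °C
Reagents that add atoms: none
Why: Friedel–Crafts acylation: the only activated aromatic C–H left in 21 is the ring A carbon ortho to two benzyloxy groups and para to the third, so the acylium ion from 23 can enter only there, and the stereocentre is carried over unchanged from 23 because neither the low-temperature Lewis acid conditions nor the twisted, fully substituted aryl ketone favour enolisation.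

Step 13
Reactants: 24 (2R)-1-{2,4,6-tris(benzyloxy)-3,5-bis[3-acetyl-2-hydroxy-4-methoxy-5-methyl-6-(triisopropylsilyloxy)benzyl]phenyl}-2-methylbutan-1-one
Product: 25 (2R)-1-[2,4,6-tris(benzyloxy)-3,5-bis(3-acetyl-2,6-dihydroxy-4-methoxy-5-methylbenzyl)phenyl]-2-methylbutan-1-one
Conditions: Bu4NF, AcOH, THF, 0 °C
Reagents that add atoms: none
Why: Fluoride-induced cleavage of the two aryl silyl ethers; acetic acid buffers the phenoxides so that the ketone next to the stereocentre is not enolised.

Step 14
Reactants: 25 (2R)-1-[2,4,6-tris(benzyloxy)-3,5-bis(3-acetyl-2,6-dihydroxy-4-methoxy-5-methylbenzyl)phenyl]-2-methylbutan-1-one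
Product: 26 (2R)-1-[3,5-bis(3-acetyl-2,6-dihydroxy-4-methoxy-5-methylbenzyl)-2,4,6-trihydroxyphenyl]-2-methylbutan-1-one (CNP0201397.1)
Conditions: H2 (1 atm), 10% Pd/C, EtOAc–MeOH, rt
Reagents that add atoms: none
Why: Hydrogenolysis of the three benzyl ethers over Pd/C under neutral conditions; the hydrogen-bonded aryl ketones, the methyl ethers and the stereocentre should not be affected, and filtration and evaporation deliver the polyphenol without exposure to acid or base.

**Compound list**

1 | phloroglucinol (benzene-1,3,5-triol) | Oc1cc(O)cc(O)c1 | starting material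
2 | 1,3,5-tris(benzyloxy)benzene | C(c1ccccc1)Oc1cc(OCc2ccccc2)cc(OCc2ccccc2)c1 | intermediate
3 | 1,3,5-tris(benzyloxy)-2,4-dibromobenzene | C(c1ccccc1)Oc1cc(OCc2ccccc2)c(Br)c(OCc2ccccc2)c1Br | intermediate
4 | ethyl bromoacetate | CCOC(=O)CBr | starting material
5 | bromo(2-ethoxy-2-oxoethyl)zinc (Reformatsky reagent, formed in situ) | CCOC(=O)C[Zn]Br | intermediate
6 | diethyl 2,2'-[2,4,6-tris(benzyloxy)-1,3-phenylene]diacetate | C(c1ccccc1)Oc1cc(OCc2ccccc2)c(CC(=O)OCC)c(OCc2ccccc2)c1CC(=O)OCC | intermediate
7 | dilithium 3,3'-[2,4,6-tris(benzyloxy)-1,3-phenylene]bis(prop-1-yn-1-olate) (bis(ynolate), formed in situ) | C(c1ccccc1)Oc1cc(OCc2ccccc2)c(CC#C[O-])c(OCc2ccccc2)c1CC#C[O-].[Li+].[Li+] | intermediate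
8 | 1,3,5-tris(benzyloxy)-2,4-bis[3-(triisopropylsilyloxy)prop-2-yn-1-yl]benzene | C(c1ccccc1)Oc1cc(OCc2ccccc2)c(CC#CO[Si](C(C)C)(C(C)C)C(C)C)c(OCc2ccccc2)c1CC#CO[Si](C(C)C)(C(C)C)C(C)C | intermediate
9 | 2-chloro-1,1-dimethoxyethane | COC(CCl)OC | starting material
10 | sodium methoxyethynide (formed in situ) | [Na+].[C-]#COC | intermediate
11 | 1-methoxyprop-1-yne | CC#COC | intermediate
12 | 3-methoxy-2-methylcyclobut-2-en-1-one | COC1=C(C)C(=O)C1 | intermediate
13 | 3-methoxy-2-methylbuta-1,3-dien-1-one (vinylketene, formed in situ) | C=C(OC)C(C)=C=O | intermediate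
14 | 1,3,5-tris(benzyloxy)-2,4-bis{[3-(1-methoxyvinyl)-3-methyl-4-oxo-2-(triisopropylsilyloxy)cyclobut-1-en-1-yl]methyl}benzene (twofold cyclobutenone adduct, formed in situ, mixture of diastereomers) | C(c1ccccc1)Oc1cc(OCc2ccccc2)c(CC2=C(O[Si](C(C)C)(C(C)C)C(C)C)C(C)(C(=C)OC)C2=O)c(OCc2ccccc2)c1CC1=C(O[Si](C(C)C)(C(C)C)C(C)C)C(C)(C(=C)OC)C1=O | intermediate
15 | 1,3,5-tris(benzyloxy)-2,4-bis[5-methoxy-4-methyl-2-(oxomethylidene)-3-(triisopropylsilyloxy)hexa-3,5-dien-1-yl]benzene (bis(dienylketene), formed in situ; ketene and methoxyvinyl groups cis on the central double bond) | C(c1ccccc1)Oc1cc(OCc2ccccc2)c(CC(=C=O)/C(O[Si](C(C)C)(C(C)C)C(C)C)=C(C)\C(OC)=C)c(OCc2ccccc2)c1CC(=C=O)/C(O[Si](C(C)C)(C(C)C)C(C)C)=C(C)\C(OC)=C | intermediate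
16 | 1,3,5-tris(benzyloxy)-2,4-bis{[4-methoxy-3-methyl-6-oxo-2-(triisopropylsilyloxy)cyclohexa-1,3-dien-1-yl]methyl}benzene (bis(cyclohexadienone), formed in situ) | C(c1ccccc1)Oc1cc(OCc2ccccc2)c(CC2=C(O[Si](C(C)C)(C(C)C)C(C)C)C(C)=C(OC)CC2=O)c(OCc2ccccc2)c1CC1=C(O[Si](C(C)C)(C(C)C)C(C)C)C(C)=C(OC)CC1=O | intermediate
17 | 1,3,5-tris(benzyloxy)-2,4-bis[2-hydroxy-4-methoxy-5-methyl-6-(triisopropylsilyloxy)benzyl]benzene | C(c1ccccc1)Oc1cc(OCc2ccccc2)c(Cc2c(O)cc(OC)c(C)c2O[Si](C(C)C)(C(C)C)C(C)C)c(OCc2ccccc2)c1Cc1c(O)cc(OC)c(C)c1O[Si](C(C)C)(C(C)C)C(C)C | intermediate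
18 | 1,3,5-tris(benzyloxy)-2,4-bis[2-hydroxy-3-(hydroxymethyl)-4-methoxy-5-methyl-6-(triisopropylsilyloxy)benzyl]benzene (formed in situ) | C(c1ccccc1)Oc1cc(OCc2ccccc2)c(Cc2c(O)c(CO)c(OC)c(C)c2O[Si](C(C)C)(C(C)C)C(C)C)c(OCc2ccccc2)c1Cc1c(O)c(CO)c(OC)c(C)c1O[Si](C(C)C)(C(C)C)C(C)C | intermediate
19 | 1,3,5-tris(benzyloxy)-2,4-bis[3-formyl-2-hydroxy-4-methoxy-5-methyl-6-(triisopropylsilyloxy)benzyl]benzene | C(c1ccccc1)Oc1cc(OCc2ccccc2)c(Cc2c(O)c(C=O)c(OC)c(C)c2O[Si](C(C)C)(C(C)C)C(C)C)c(OCc2ccccc2)c1Cc1c(O)c(C=O)c(OC)c(C)c1O[Si](C(C)C)(C(C)C)C(C)C | intermediate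
20 | 1,3,5-tris(benzyloxy)-2,4-bis[2-hydroxy-3-(1-hydroxyethyl)-4-methoxy-5-methyl-6-(triisopropylsilyloxy)benzyl]benzene (carbinol centres unassigned, mixture) | C(c1ccccc1)Oc1cc(OCc2ccccc2)c(Cc2c(O)c(C(C)O)c(OC)c(C)c2O[Si](C(C)C)(C(C)C)C(C)C)c(OCc2ccccc2)c1Cc1c(O)c(C(C)O)c(OC)c(C)c1O[Si](C(C)C)(C(C)C)C(C)C | intermediate
21 | 1,3,5-tris(benzyloxy)-2,4-bis[3-acetyl-2-hydroxy-4-methoxy-5-methyl-6-(triisopropylsilyloxy)benzyl]benzene | C(c1ccccc1)Oc1cc(OCc2ccccc2)c(Cc2c(O)c(C(C)=O)c(OC)c(C)c2O[Si](C(C)C)(C(C)C)C(C)C)c(OCc2ccccc2)c1Cc1c(O)c(C(C)=O)c(OC)c(C)c1O[Si](C(C)C)(C(C)C)C(C)C | intermediate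
22 | (R)-2-methylbutanoic acid | CC[C@@H](C)C(=O)O | starting material
23 | (R)-2-methylbutanoyl chloride | CC[C@@H](C)C(=O)Cl | intermediate
24 | (2R)-1-{2,4,6-tris(benzyloxy)-3,5-bis[3-acetyl-2-hydroxy-4-methoxy-5-methyl-6-(triisopropylsilyloxy)benzyl]phenyl}-2-methylbutan-1-one | CC[C@@H](C)C(=O)c1c(OCc2ccccc2)c(Cc2c(O)c(C(C)=O)c(OC)c(C)c2O[Si](C(C)C)(C(C)C)C(C)C)c(OCc2ccccc2)c(Cc2c(O)c(C(C)=O)c(OC)c(C)c2O[Si](C(C)C)(C(C)C)C(C)C)c1OCc1ccccc1 | intermediate
25 | (2R)-1-[2,4,6-tris(benzyloxy)-3,5-bis(3-acetyl-2,6-dihydroxy-4-methoxy-5-methylbenzyl)phenyl]-2-methylbutan-1-one | CC[C@@H](C)C(=O)c1c(OCc2ccccc2)c(Cc2c(O)c(C(C)=O)c(OC)c(C)c2O)c(OCc2ccccc2)c(Cc2c(O)c(C(C)=O)c(OC)c(C)c2O)c1OCc1ccccc1 | intermediate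
26 | (2R)-1-[3,5-bis(3-acetyl-2,6-dihydroxy-4-methoxy-5-methylbenzyl)-2,4,6-trihydroxyphenyl]-2-methylbutan-1-one (CNP0201397.1) | CC[C@@H](C)C(=O)c1c(O)c(Cc2c(O)c(C)c(OC)c(C(C)=O)c2O)c(O)c(Cc2c(O)c(C)c(OC)c(C(C)=O)c2O)c1O | target

**Step count**

Total: 14 steps. Longest linear sequence: 11 steps (1, 2, 3, 4, 7, 8, 9, 10, 12, 13, 14) from phloroglucinol.

**Steps most likely to fail**

Step 4 (twofold ynolate homologation and silylation). What may go wrong: proton transfer from the benzylic CH2 of the arylacetate to the carbenoid or amide base competes with addition to the carbonyl, and the second ester arm lags behind the first, so that mixtures result; lithiation of the benzyl ethers by excess butyllithium on warming is a further loss channel. Fallback, from 6 back to 8, in which the ynolate is made by oxidation of an acetylide instead of by carbenoid rearrangement: 6 is reduced with i-Bu2AlH (CH2Cl2, −78 °C) to 2,2'-[2,4,6-tris(benzyloxy)-1,3-phenylene]diacetaldehyde F1. The Ohira–Bestmann reagent (dimethyl (1-diazo-2-oxopropyl)phosphonate, K2CO3, MeOH) converts F1 into 1,3,5-tris(benzyloxy)-2,4-di(prop-2-yn-1-yl)benzene F2. Deprotonation of both terminal alkynes (LiN(SiMe3)2, THF, −78 °C), oxidation of the lithium acetylides with LiOOt-Bu to the same bis(ynolate) 7 and silylation with TIPSOTf then give 8.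

Step 7 (twofold benzannulation). What may go wrong: ring opening of the alkoxy-stabilised cyclobutenone is slow at temperatures at which the siloxyalkyne begins to rearrange by silyl shift, and the phenol formed in the first annulation captures vinylketene as an aryl ester before the second arm has reacted. Fallback, from 8 back to 17, in which vinylketene 13 is generated at room temperature by a photochemical Wolff rearrangement instead of by thermal ring opening: 2-methoxypent-1-en-3-one F3 (from 1-methoxyvinyllithium and N-methoxy-N-methylpropanamide) is trifluoroacetylated (LiN(SiMe3)2, CF3CO2CH2CF3) to 1,1,1-trifluoro-5-methoxy-3-methylhex-5-ene-2,4-dione F4. Detrifluoroacetylative diazo transfer (MsN3, Et3N, MeCN) converts F4 into 4-diazo-2-methoxypent-1-en-3-one F5. Irradiation of F5 (350 nm, CH2Cl2, rt) in the presence of 8 releases 13 slowly and at low concentration, and brief warming of the adduct 14 completes the passage through 15 and 16 to 17.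

Step 12 (acylation of ring A). What may go wrong: attack at the crowded ring A carbon is slowed by the two flanking benzyloxy groups, so that Lewis acid-induced loss of benzyl groups, O-acylation of the outer-ring phenols or cleavage at the diarylmethane carbons takes over; a long-lived acylium ion could also lose its α-proton to a ketene, which would erode the configuration. Fallback, from 21 to 26, in which the protecting groups are removed first and the free phloroglucinol ring is acylated: 21 is desilylated (Bu4NF, AcOH, THF) to 1,3,5-tris(benzyloxy)-2,4-bis(3-acetyl-2,6-dihydroxy-4-methoxy-5-methylbenzyl)benzene F6. Hydrogenolysis (H2, Pd/C) gives 2,4-bis(3-acetyl-2,6-dihydroxy-4-methoxy-5-methylbenzyl)benzene-1,3,5-triol F7, whose ring A is far more nucleophilic and unhindered at its one free carbon, so that the acylating species should be captured quickly. Friedel–Crafts acylation of F7 with 23 (BF3·OEt2, CH2Cl2–dioxane, 0 °C → rt, a Lewis acid that leaves aryl methyl ethers intact) then gives 26 directly.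

**Further compounds**

F1 | step 4 | 2,2'-[2,4,6-tris(benzyloxy)-1,3-phenylene]diacetaldehyde | C(c1ccccc1)Oc1cc(OCc2ccccc2)c(CC=O)c(OCc2ccccc2)c1CC=O
F2 | step 4 | 1,3,5-tris(benzyloxy)-2,4-di(prop-2-yn-1-yl)benzene | C(c1ccccc1)Oc1cc(OCc2ccccc2)c(CC#C)c(OCc2ccccc2)c1CC#C
F3 | step 7 | 2-methoxypent-1-en-3-one | C=C(OC)C(=O)CC
F4 | step 7 | 1,1,1-trifluoro-5-methoxy-3-methylhex-5-ene-2,4-dione | C=C(OC)C(=O)C(C)C(=O)C(F)(F)F
F5 | step 7 | 4-diazo-2-methoxypent-1-en-3-one | C=C(OC)C(=O)C(C)=[N+]=[N-]
F6 | step 12 | 1,3,5-tris(benzyloxy)-2,4-bis(3-acetyl-2,6-dihydroxy-4-methoxy-5-methylbenzyl)benzene | C(c1ccccc1)Oc1cc(OCc2ccccc2)c(Cc2c(O)c(C(C)=O)c(OC)c(C)c2O)c(OCc2ccccc2)c1Cc1c(O)c(C(C)=O)c(OC)c(C)c1O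
F7 | step 12 | 2,4-bis(3-acetyl-2,6-dihydroxy-4-methoxy-5-methylbenzyl)benzene-1,3,5-triol | Oc1cc(O)c(Cc2c(O)c(C(C)=O)c(OC)c(C)c2O)c(O)c1Cc1c(O)c(C(C)=O)c(OC)c(C)c1O
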